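(Readings and results were computed on assumed constants; noise was put on by code.)

Winter cannot have stalled for want of substrate, since 26.2% of it still stands at 12.0 h, while in noon it has fallen to 0% by 4.00 h. In these closed, isothermal flasks the substrate and two partners, A and B, give an open intermediate, a target and a side product.

| setting | winter | noon | alder | birch | cedar |
|---|---|---|---|---|---|
| substrate | 0.020 M | 0.020 M | 0.020 M | 0.020 M | 0.020 M |
| partner A | 0.019 M | 0.019 M | 0.0190 M | 0.0190 M | 0.0190 M |
| partner B | 0.034 M | 0.053 M | 0.0240 M | 0.0240 M | 0.0240 M |
| temperature | 98 °C | 114 °C | 90 °C | 105 °C | 120 °C |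
| remark | run made earlier | run made earlier |  |  |  |
| time |  |  | 20 h | 20 h | 20 h |

| run | time / h | side product / % | open intermediate / % | target / % | substrate / % |
|---|---|---|---|---|---|
| winter | 2.00 | 17.2 | 2.6 | 44.6 | 35.6 |
| winter | 4.00 | 18.6 | 0 | 51.5 | 26.5 |
| winter | 6.00 | 20.3 | 1.5 | 52.5 | 24.5 |
| winter | 8.00 | 20.7 | 0 | 53.1 | 24.7 |
| winter | 10.0 | 22.5 | 0 | 54.6 | 25.6 |
| winter | 12.0 | 21.4 | 1.2 | 52.6 | 26.2 |
| noon | 0.667 | 40.1 | 4.3 | 48.1 | 7.4 |
| noon | 1.33 | 47.2 | 0.5 | 52.5 | 0.1 |
| noon | 2.00 | 47.6 | 1.1 | 53.9 | 0.7 |
| noon | 2.50 | 47.2 | 0 | 53.8 | 1.5 |
| noon | 3.00 | 49.2 | 0 | 52.5 | 1.2 |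
| noon | 4.00 | 47.1 | 1.5 | 55.1 | 0 |

(scatter of a reading: 1 percentage point)

- the analysis behind the earlier runs scatters by 1 percentage point, standard deviation

- which of these there is most of at the end, counted by the substrate in it, alder (target / substrate / open intermediate / side product)
- which of these there is most of at the end, counted by the substrate in it, birch (target / substrate / open intermediate / side product)
- which of these there is most of at the end, counted by the substrate in it, cedar (target / substrate / open intermediate / side product)
- how much there is at the end of the one of these that leads, in percent of the substrate charged: alder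
- how much there is at the end of the one of these that leads, in percent of the substrate charged: birch
- how much there is at the end of the one of these that leads, in percent of the substrate charged: cedar

What stops winter? Write c_S, c_A and c_B for the charges of substrate, partner A and partner B, and form σ = (c_B − c_A)/c_S. For winter, σ is 75.0%, so if partner A takes one partner B each and the substrate gets one from what remains, 25.0% of the substrate stays. This one-for-one count is my own reckoning, not the forecast's, and the winter readings from 6.00 h on lie between 24.5% and 26.2%.

Does noon fit? Its σ is 170%, above the whole substrate charge. On this count control changes hands at σ equal to 100%: below it partner B is the limiting reagent, above it the substrate is, and noon's substrate reads 0.1% by 1.33 h.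

Is 20 h long enough at 90 °C? Winter reads level from about 6.00 h and noon from about 1.33 h, a factor of 4.51, but noon differs from winter in partner B as well as in temperature, 0.053 M against 0.034 M. Taking that factor as temperature alone, with alder half that temperature gap below winter, gives a rough estimate of 12.7 h, shorter than the time allowed, and alder's smaller partner B charge is not in that estimate.

Alder, birch and cedar share one charge, so σ is 25.0% in each: this partner-B surplus, partner B charged beyond partner A per substrate charged, has no temperature in it. I expect 75.0% substrate left, more than the converted share, however heat divides that share.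

The forecast also names substrate in each flask, but at 47%, 49% and 53%, counting “about 2 B per target and 3 per side product”.

    open intermediate + second intermediate → target (k = 3.00 L mol⁻¹ min⁻¹, Ea = 56.0 kJ mol⁻¹)
    open intermediate → side product (k = 0.0100 min⁻¹, Ea = 116 kJ mol⁻¹)
    substrate + partner B → open intermediate (k = 0.990 L mol⁻¹ min⁻¹, Ea = 54.0 kJ mol⁻¹)
    partner B + partner A → second intermediate (k = 11.0 L mol⁻¹ min⁻¹, Ea = 54.0 kJ mol⁻¹)
    (constants at 90 °C)

Substrate leads in alder, birch and cedar at 72.4%, 72.4% and 72.4%, which is 25 percentage points, 23 points and 19 points above the forecast. Alder ends with 0% of its partner B and 2.76% of its partner A free. Counting in σ just the partner A that reacted gives 72.4% substrate left in alder. In a flask like cedar but charged with 0.096 M of partner B, σ is 385%, above the crossing, and that flask ends with 0% of its substrate.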